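**Plan**

- The retrosynthesis first cuts O1–C2 (cyclodehydration of an o-hydroxyaryl 1,3-diketone), then C4–C4a and C3–C4 together, so that C4 leaves as carbon monoxide between a ring A aryl iodide and a ring B methoxyacetyl ketone.
- This is possible because C4 is an isolated carbonyl carbon between C4a and the methoxy-bearing C3. Ring A carries five oxygens in the symmetric order O(8a), OMe(8), OH(7), OMe(6), OH(5), so its precursor has a single C–H and two equivalent ortho oxygens.
- Forward, the ring A iodide is built from 2,6-dimethoxyphenol (MOM ether, double bromination, double hydroxylation, MOM ethers, lithiation–iodination). The ring B ketone comes from 1-bromo-2,4,5-trimethoxybenzene and a Weinreb amide.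
- Iodide, carbon monoxide and ketone are joined to an open-chain 1,3-diketone (no ring formed). Ring C closes last, in the acid treatment that also removes the three MOM groups.
- The target has no stereocentre. The one centre of the diketone is racemic, enolisable and becomes sp2 C3 on ring closure.

Key step: step 7

Assumption: the open-chain 1,3-diketone is drawn in its keto form, and 1-bromo-2,4,5-trimethoxybenzene and N,2-dimethoxy-N-methylacetamide are taken as purchasable, which avoids a Friedel–Crafts reaction with methoxyacetyl chloride.

Step 1
Reactants: 1 2,6-dimethoxyphenol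
Product: 2 1,3-dimethoxy-2-(methoxymethoxy)benzene
Conditions: MOMCl, iPr2NEt, CH2Cl2, 0 °C → rt
Reagents that add atoms: chloromethyl methyl ether (MOMCl), COCCl
Why: O-alkylation of the phenol (MOM protection, Williamson type) should be clean, and the resulting central ether is twisted out of the ring plane by its two neighbours, so it no longer directs an electrophile to its para position.

Step 2
Reactants: 2 1,3-dimethoxy-2-(methoxymethoxy)benzene
Product: 4 1,5-dibromo-2,4-dimethoxy-3-(methoxymethoxy)benzene, via monobromide 3 (not isolated)
Conditions: NBS (2.1 equiv), MeCN, 0 °C → rt, dark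
Reagents that add atoms: N-bromosuccinimide, O=C1CCC(=O)N1Br
Why: Electrophilic aromatic bromination should place each bromine ortho/para to the flanking methoxy groups, as 1,2,3-trialkoxybenzenes are substituted at C4 and then C6, and the dibromide is deactivated towards a third substitution.

Step 3
Reactants: 4 1,5-dibromo-2,4-dimethoxy-3-(methoxymethoxy)benzene
Product: 6 4,6-dimethoxy-5-(methoxymethoxy)benzene-1,3-diol, via bromophenol 5 (not isolated)
Conditions: Pd2(dba)3 (2 mol %), tBuXPhos (8 mol %), KOH (6 equiv), 1,4-dioxane/H2O, 100 °C, degassed; then aq. citric acid to pH 5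
Reagents that add atoms: potassium hydroxide, [K+].[OH-]
Why: Palladium-catalysed hydroxylation of aryl bromides with hydroxide (C–O cross-coupling of the Buchwald–Hartwig type) should convert both C–Br bonds, since the bulky biarylphosphine favours C–O reductive elimination over diaryl ether formation and the MOM and methyl ethers are inert to hot aqueous base.

Step 4
Reactants: 6 4,6-dimethoxy-5-(methoxymethoxy)benzene-1,3-diol
Product: 8 2,4-dimethoxy-1,3,5-tris(methoxymethoxy)benzene, via mono-MOM phenol 7 (not isolated)
Conditions: MOMCl (2.6 equiv), iPr2NEt, CH2Cl2, 0 °C → rt, under argon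
Reagents that add atoms: chloromethyl methyl ether (MOMCl), COCCl
Why: MOM protection (O-alkylation) of both phenols should proceed as in step 1 and puts two equivalent acetal directing groups on either side of the only ring C–H.

Step 5
Reactants: 8 2,4-dimethoxy-1,3,5-tris(methoxymethoxy)benzene
Product: 10 2-iodo-4,6-dimethoxy-1,3,5-tris(methoxymethoxy)benzene, via aryllithium 9 (not isolated)
Conditions: n-BuLi (1.2 equiv), THF, 0 °C; then I2, −78 °C → rt; aq. Na2S2O3
Reagents that add atoms: iodine, [I][I]
Why: Directed ortho-metalation between two MOM ethers followed by iodinolysis is a standard sequence, and because 8 has a single aromatic hydrogen the iodine can only enter the carbon that becomes C4a.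

Step 6
Reactants: 11 1-bromo-2,4,5-trimethoxybenzene; 12 N,2-dimethoxy-N-methylacetamide
Product: 15 2-methoxy-1-(2,4,5-trimethoxyphenyl)ethan-1-one, via aryllithium 13 (not isolated), via tetrahedral lithium adduct 14 (not isolated)
Conditions: n-BuLi (1.05 equiv), THF, −78 °C; then 12, −78 → 0 °C; 1 M HCl, 0 °C
Reagents that add atoms: none
Why: Bromine–lithium exchange followed by a Weinreb ketone synthesis should give the ketone by single addition, the chelated tetrahedral adduct holding until the acidic quench, and it avoids the loss of CO to a methoxymethyl cation that threatens Lewis-acid activation of methoxyacetyl chloride.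

Step 7
Reactants: 10 2-iodo-4,6-dimethoxy-1,3,5-tris(methoxymethoxy)benzene; 15 2-methoxy-1-(2,4,5-trimethoxyphenyl)ethan-1-one; 16 carbon monoxide
Product: 17 1-[3,5-dimethoxy-2,4,6-tris(methoxymethoxy)phenyl]-2-methoxy-3-(2,4,5-trimethoxyphenyl)propane-1,3-dione (racemic)
Conditions: Pd(dba)2 (5 mol %), Xantphos (6 mol %), MgCl2 (1.5 equiv), Et3N (3 equiv), 15 (1.5 equiv), CO (1 atm), 1,4-dioxane, 80 °C; aq. NH4Cl
Reagents that add atoms: none
Why: Zerovalent palladium adds oxidatively to the C–I bond of 10 and migratory insertion of CO gives an aroylpalladium iodide, which makes C4–C4a; the magnesium enolate of 15, formed by soft enolisation and held as a chelate by its α-methoxy group, then replaces iodide and reductive elimination makes C3–C4. The closest known reaction is the palladium-catalysed carbonylative α-arylation of aryl ketones with aryl iodides to 1,3-diketones. No ring is closed here; the pyranone ring is left to step 8. The only new stereocentre, the methoxy-bearing carbon between the two carbonyls, is enolisable, forms without control as the racemate and is erased when it becomes C3 of the flavone. The step needs carbonylative rather than direct arylation, C- rather than O-acylation and a single acylation. The two ortho MOM ethers slow direct aryl–enolate coupling so that CO insertion comes first, the magnesium chelate steers the acyl group to carbon, 15 has one enolisable carbon only, and the product is withdrawn at once as its magnesium diketonate.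

Step 8
Reactants: 17 1-[3,5-dimethoxy-2,4,6-tris(methoxymethoxy)phenyl]-2-methoxy-3-(2,4,5-trimethoxyphenyl)propane-1,3-dione
Product: 20 5,7-dihydroxy-3,6,8,2',4',5'-hexamethoxyflavone, via triphenol diketone 18 (not isolated), via hemiketal 19 (not isolated)
Conditions: 3 M HCl in MeOH, 55 °C
Reagents that add atoms: none
Why: Acid-catalysed acetal methanolysis frees the three phenols and the o-hydroxyaryl 1,3-diketone then cyclodehydrates as in the closing stage of a Baker–Venkataraman flavone synthesis, either ortho phenol adding 6-exo-trig to the ring B aroyl carbonyl before loss of water, and since the two ortho oxygens are equivalent only one flavone can form and a Wessely–Moser interchange would be degenerate.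

**Compound list**

1 | 2,6-dimethoxyphenol | COc1cccc(OC)c1O | starting material
2 | 1,3-dimethoxy-2-(methoxymethoxy)benzene | COCOc1c(OC)cccc1OC | intermediate
3 | 1-bromo-2,4-dimethoxy-3-(methoxymethoxy)benzene | COCOc1c(OC)ccc(Br)c1OC | intermediate
4 | 1,5-dibromo-2,4-dimethoxy-3-(methoxymethoxy)benzene | COCOc1c(OC)c(Br)cc(Br)c1OC | intermediate
5 | 5-bromo-2,4-dimethoxy-3-(methoxymethoxy)phenol | COCOc1c(OC)c(O)cc(Br)c1OC | intermediate
6 | 4,6-dimethoxy-5-(methoxymethoxy)benzene-1,3-diol | COCOc1c(OC)c(O)cc(O)c1OC | intermediate
7 | 2,4-dimethoxy-3,5-bis(methoxymethoxy)phenol | COCOc1cc(O)c(OC)c(OCOC)c1OC | intermediate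
8 | 2,4-dimethoxy-1,3,5-tris(methoxymethoxy)benzene | COCOc1cc(OCOC)c(OC)c(OCOC)c1OC | intermediate
9 | [3,5-dimethoxy-2,4,6-tris(methoxymethoxy)phenyl]lithium | [Li]c1c(OCOC)c(OC)c(OCOC)c(OC)c1OCOC | intermediate
10 | 2-iodo-4,6-dimethoxy-1,3,5-tris(methoxymethoxy)benzene | COCOc1c(I)c(OCOC)c(OC)c(OCOC)c1OC | intermediate
11 | 1-bromo-2,4,5-trimethoxybenzene | COc1cc(OC)c(Br)cc1OC | starting material
12 | N,2-dimethoxy-N-methylacetamide | COCC(=O)N(C)OC | starting material
13 | (2,4,5-trimethoxyphenyl)lithium | [Li]c1cc(OC)c(OC)cc1OC | intermediate
14 | lithium 2-methoxy-1-[methoxy(methyl)amino]-1-(2,4,5-trimethoxyphenyl)ethan-1-olate (racemic) | COCC(O[Li])(N(C)OC)c1cc(OC)c(OC)cc1OC | intermediate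
15 | 2-methoxy-1-(2,4,5-trimethoxyphenyl)ethan-1-one | COCC(=O)c1cc(OC)c(OC)cc1OC | intermediate
16 | carbon monoxide | [C-]#[O+] | starting material
17 | 1-[3,5-dimethoxy-2,4,6-tris(methoxymethoxy)phenyl]-2-methoxy-3-(2,4,5-trimethoxyphenyl)propane-1,3-dione (racemic, enolisable centre) | COCOc1c(C(=O)C(OC)C(=O)c2cc(OC)c(OC)cc2OC)c(OCOC)c(OC)c(OCOC)c1OC | intermediate
18 | 2-methoxy-1-(2,4,6-trihydroxy-3,5-dimethoxyphenyl)-3-(2,4,5-trimethoxyphenyl)propane-1,3-dione (racemic) | COc1c(O)c(OC)c(O)c(C(=O)C(OC)C(=O)c2cc(OC)c(OC)cc2OC)c1O | intermediate
19 | 2,5,7-trihydroxy-3,6,8-trimethoxy-2-(2,4,5-trimethoxyphenyl)-2,3-dihydro-4H-chromen-4-one (mixture of stereoisomers) | COc1cc(OC)c(C2(O)Oc3c(OC)c(O)c(OC)c(O)c3C(=O)C2OC)cc1OC | intermediate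
20 | 5,7-dihydroxy-3,6,8,2',4',5'-hexamethoxyflavone | COc1cc(OC)c(-c2oc3c(OC)c(O)c(OC)c(O)c3c(=O)c2OC)cc1OC | target

**Step count and risks**

Total steps: 8. Longest linear sequence: 7 steps (steps 1 to 5, then 7 and 8, from compound 1); step 6 is the one-step side branch.

Steps most likely to fail:

Step 7. Capture of the doubly ortho-substituted aroylpalladium by the magnesium enolate may be slow, so that protodeiodination, direct α-arylation or O-acylation of the enolate could take over. The fallback makes the same two bonds in separate events and sets out from arene 8. Lithiation as in step 5 gives aryllithium 9, which would be quenched with CO2 (THF, −78 °C → rt, then cold dilute HCl to pH 3) to give 3,5-dimethoxy-2,4,6-tris(methoxymethoxy)benzoic acid F1. Treatment with 1-chloro-N,N,2-trimethylprop-1-en-1-amine (CH2Cl2, 0 °C → rt, neutral conditions that spare the acetals) should give 3,5-dimethoxy-2,4,6-tris(methoxymethoxy)benzoyl chloride F2. A Claisen-type C-acylation of ketone 15 under soft enolisation (MgBr2·OEt2, iPr2NEt, CH2Cl2, 0 °C → rt) would then return to diketone 17, with C4 drawn from CO2 instead of CO.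

Step 3. The second C–O coupling may stall once the first phenoxide has formed, and diaryl ether formation or oxidative degradation of the electron-rich diphenoxide in hot base may erode the material. The fallback sets out from dibromide 4. Miyaura borylation (B2pin2, Pd(dppf)Cl2, KOAc, 1,4-dioxane, 90 °C) should give 2,2'-[4,6-dimethoxy-5-(methoxymethoxy)-1,3-phenylene]bis(4,4,5,5-tetramethyl-1,3,2-dioxaborolane) F3. Oxidation of both C–B bonds (NaBO3·4H2O, THF/H2O, rt) would return to diol 6 without exposure to hot hydroxide.

Step 8. Retro-Claisen methanolysis of the congested diketone, or arrest at the hemiketal stage, may compete with ring closure in hot methanolic acid. The fallback sets out from diketone 17 and separates deprotection from ring closure, both without a nucleophilic solvent. Bromotrimethylsilane (CH2Cl2, −30 → 0 °C, then aq. NaHCO3) should cleave the three acetals and allow triphenol diketone 18, in equilibrium with hemiketal 19, to be isolated. Catalytic p-toluenesulfonic acid in toluene at reflux with azeotropic removal of water should then dehydrate it and arrive at target 20.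

**Further compounds**

F1 | step 7 | 3,5-dimethoxy-2,4,6-tris(methoxymethoxy)benzoic acid | COCOc1c(C(=O)O)c(OCOC)c(OC)c(OCOC)c1OC
F2 | step 7 | 3,5-dimethoxy-2,4,6-tris(methoxymethoxy)benzoyl chloride | COCOc1c(C(Cl)=O)c(OCOC)c(OC)c(OCOC)c1OC
F3 | step 3 | 2,2'-[4,6-dimethoxy-5-(methoxymethoxy)-1,3-phenylene]bis(4,4,5,5-tetramethyl-1,3,2-dioxaborolane) | COCOc1c(OC)c(B2OC(C)(C)C(C)(C)O2)cc(B2OC(C)(C)C(C)(C)O2)c1OC
F0 | step 8 | none | none
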